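X was slow: it needed 1.1 min to halve by its first step alone, longer than D needed to halve by its loss to Q alone (0.70 min).

    X → L (k1 = 0.0102 s⁻¹)
    L → Z (k2 = 0.0286 s⁻¹)
    Z → D (k3 = 0.236 s⁻¹)
    D → Q (k4 = 0.0166 s⁻¹)
    X + D → X.D (k5 = 0.00566 M⁻¹ s⁻¹)

- red: X 0.80 M; time 2.5 min; a closed flask charged with all of it at once and left for 2.5 min
- amber: X 0.80 M; one stirred flow tank at steady state, fed with the mixture as stated, mean residence time 2.5 min

- the set-up with the highest share of D in all that became D or Q or X.D, at the outlet or at the end ("none" if the first two lie within 2 percentage points) (red / amber / none)
- share of D in all that became D or Q or X.D, at the outlet or at the end, red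
- share of D in all that became D or Q or X.D, at the outlet or at the end, amber

- in percentages every species weighs as the X in it: one X.D counts as two
- the stated concentrations are those of everything mixed, before any reaction; amounts are the same in each set-up
- run time (red): 2.5 min

1. I worked with fractions left. The share asked is D against D plus what D became, with X.D counted double.

2. At a given amount of X, D's loss to X.D is pseudo-first-order. Per Q formed, doubled X.D forms in proportion to the fraction of X left. At the charged X, that ratio is the side weight, 0.546.

3. First setting, the vessel. In the amber tank, the balances gave Q as D times the loss constant times the residence time. I set aside X lost to X.D, so I reckoned the fraction of X left in amber as 0.395. The amber share came to 24.8 %.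

4. Second setting, the time. For red at 2.5 min, I used exponential fractions left, ignoring Z and X.D. That gave D 24.0 % and Q 43.1 % of the charge. For the fraction of X left in red I took the one at half the time, reckoned as 0.465, so I reckoned doubled X.D per Q as 0.254. The red share came to 30.7 %.

5. Red led amber by 5.9 percentage points, more than the margin, so I chose red.

The forecast gave red, with 32.6 % for red, above mine, and 24.9 % for amber, saying “a larger share of D is lost there”.

The simulation gave red, with 32.1 % for red and 24.9 % for amber.

At the end, red held X.D 8.01 % and Q 38.5 %, or 0.208 per Q, against my 0.254. The neighbouring flask was red stopped at 1.0 min. Side weight times the fraction of X left at half that time gave 0.402. That flask held X.D 2.26 % and Q 6.45 %, or 0.350 per Q. With its D 15.6 %, my weight gave a share of 63.3 %. The simulated share in that flask was 64.2 %.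

The numbers of this flask are made up; the run is a simulation.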